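**Plan**

1. Guaiane numbering is used: five-membered ring C1–C5 (C1 ring-fusion CH, C3 ketone, C4=C5), seven-membered ring C1, C5, C6–C10 (C7 carries C11, C8 the angelate, C10 a methyl).
2. The retrosynthesis cuts the two ester C–O bonds at O8 and O11, then the two C11–CH3 bonds (back to a C7 methyl ester), then C6–C7 and C9–C10 of the seven-membered ring, and last C5=C6 and C1=C10.
3. The central cut is possible because C7 (with its carbon branch), oxygen-bearing C8 and C9 form a three-carbon unit with oxygen on the middle carbon (a siloxyvinyl carbene), and C6=C5–C1=C10 is a diene that the five-membered ring holds s-cis.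
4. Forward: the five-membered ring is bought as 2-methylcyclopentane-1,3-dione, aldol condensation adds C10 with its methyl, and Peterson methylenation adds C6. The seven-membered ring then closes in one operation by rhodium-carbene cyclopropanation of C5=C6 and [3,3] ring enlargement.
5. Stereochemistry: C10 comes from the chiral dirhodium catalyst acting on the flat, achiral triene. C7 and C8 come from a chelation-controlled reduction of the stereolabile β-keto ester on the face away from the C10 methyl. C1 comes from thermodynamic equilibration next to the enone.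
6. End game: Grignard addition makes C11, acid unmasks the enone, then O8 is angeloylated and O11 acetylated.

Key step: step 7

Assumption: the sense of induction of Rh2(R-PTAD)4, dirhodium tetrakis[(R)-(1-adamantyl)(N-phthalimido)acetate], on this new diene is inferred by analogy only; if the annulation gives the 10R series, the mirror-image catalyst Rh2(S-PTAD)4 is used and nothing else changes.

Remark on names: compound names use azulene locants (5, 6, 8, 8a correspond to guaiane C7, C8, C10, C1); the discussion uses guaiane numbers.

**Route**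

Step 1
Reactants: 1 methyl acetoacetate
Product: 2 methyl 2-diazo-3-oxobutanoate
Conditions: 4-acetamidobenzenesulfonyl azide, Et3N, MeCN, 0 to 23 °C
Reagents that add atoms: 4-acetamidobenzenesulfonyl azide, CC(=O)Nc1ccc(cc1)S(=O)(=O)N=[N+]=[N-]
Why: Regitz diazo transfer to the doubly activated methylene of a β-keto ester is a standard, high-yielding reaction.

Step 2
Reactants: 2 methyl 2-diazo-3-oxobutanoate
Product: 3 methyl 3-(tert-butyldimethylsilyloxy)-2-diazobut-3-enoate
Conditions: TBSOTf, Et3N, CH2Cl2, 0 °C
Reagents that add atoms: tert-butyldimethylsilyl trifluoromethanesulfonate, CC(C)(C)[Si](C)(C)OS(=O)(=O)C(F)(F)F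
Why: Soft enolisation and O-silylation of the methyl ketone with a silyl triflate and an amine base gives the 2-siloxyvinyl diazoacetate with the diazo group intact.

Step 3
Reactants: 4 2-methylcyclopentane-1,3-dione
Product: 5 3-ethoxy-2-methylcyclopent-2-en-1-one
Conditions: EtOH, catalytic p-TsOH, toluene, reflux, Dean–Stark trap
Reagents that add atoms: ethanol, CCO
Why: Acid-catalysed O-alkylation of the enol of a cyclic 1,3-diketone with azeotropic removal of water (vinylogous Fischer esterification) differentiates the two carbonyl groups.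

Step 4
Reactants: 5 3-ethoxy-2-methylcyclopent-2-en-1-one, 6 acetaldehyde
Product: 8 3-ethoxy-5-(1-hydroxyethyl)-2-methylcyclopent-2-en-1-one (diastereomer mixture), via lithium enolate 7 (not isolated)
Conditions: LiN(i-Pr)2, THF, −78 °C; then 6, −78 °C; AcOH quench
Reagents that add atoms: none
Why: Kinetic deprotonation of a 3-alkoxyenone with a lithium amide takes place at the α' carbon (future C1), and the cross-conjugated enolate undergoes a directed aldol addition whose two new stereocentres are removed in step 5.

Step 5
Reactants: 8 3-ethoxy-5-(1-hydroxyethyl)-2-methylcyclopent-2-en-1-one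
Product: 10 (E)-3-ethoxy-5-ethylidene-2-methylcyclopent-2-en-1-one, via mesylate 9 (not isolated)
Conditions: MsCl, Et3N, CH2Cl2, 0 °C; then DBU, 23 °C
Reagents that add atoms: none
Why: E1cB elimination of the β-mesyloxy ketone completes the aldol condensation and should give the conjugated exocyclic enone as the more stable E isomer, with the methyl group remote from the carbonyl group.

Step 6
Reactants: 10 (E)-3-ethoxy-5-ethylidene-2-methylcyclopent-2-en-1-one
Product: 12 (E)-1-ethoxy-4-ethylidene-2-methyl-3-methylidenecyclopent-1-ene, via lithium β-silylalkoxide 11 (not isolated)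
Conditions: Me3SiCH2Li (1.2 equiv), THF, −78 °C; then KOt-Bu (1.2 equiv), −78 to 0 °C; cold aqueous NaHCO3, pentane, basic alumina, used at once
Reagents that add atoms: (trimethylsilyl)methyllithium, [Li]C[Si](C)(C)C
Why: Peterson olefination, in which 1,2-addition of the organolithium to the vinylogous ester carbonyl is followed by syn elimination of the potassium β-silylalkoxide, installs C6 under basic conditions throughout, so the acid-labile enol ether and the E-ethylidene group are kept.

Step 7
Reactants: 12 (E)-1-ethoxy-4-ethylidene-2-methyl-3-methylidenecyclopent-1-ene, 3 methyl 3-(tert-butyldimethylsilyloxy)-2-diazobut-3-enoate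
Product: 14 methyl (8S)-6-(tert-butyldimethylsilyloxy)-2-ethoxy-3,8-dimethyl-1,4,7,8-tetrahydroazulene-5-carboxylate, via spiro divinylcyclopropane 13 (not isolated)
Conditions: Rh2(R-PTAD)4 (1 mol %), 2,2-dimethylbutane, −26 °C, 3 (1.3 equiv) added over 2 h; then 23 °C; Et3N-deactivated silica
Reagents that add atoms: none
Why: Rh2(R-PTAD)4 turns 3 into a donor/acceptor vinylcarbene that adds to the C5=C6 methylidene of 12, C6 first, to form the C6–C7 bond and the spirocyclopropane 13, whose siloxyvinyl group on C7 lies cis to the ethylidene arm on C5, and a boat-like [3,3] shift then joins C9 to C10 as C5–C7 breaks. The closest known reaction type is the tandem cyclopropanation/Cope rearrangement (formal (4+3) cycloaddition) of 2-siloxyvinyl diazoacetates with 1,3-dienes under chiral dirhodium carboxylate catalysis, and 12 differs from the known dienes only in its extra enol ether arm. The three-membered ring closes by carbene transfer to the alkene, and the seven-membered ring closes by ring enlargement of the cis-divinylcyclopropane (3 to 7), with release of ring strain and formation of a cyclopentadiene as driving force. The one new stereocentre, C10, is set by the catalyst, whose ligands select one enantiotopic face of the flat triene for carbene addition (the Re face at C5 for 10S), and the suprafacial boat transition state relays this to C10 through the fixed E geometry of the ethylidene group, whose methyl points outward. The step needs site selectivity for C5=C6 and the right cyclopropane geometry: the bulky carbene avoids the tetrasubstituted enol ether and the trisubstituted ethylidene alkene, the ethoxy group makes C6 the nucleophilic terminus, and the siloxyvinyl group is expected on the C1 flank because that side shows only the inward C10 hydrogen whereas the C4 flank carries a methyl group. The enol ether arm cannot take part in a [3,3] shift since C6=C5–C4=C3 is held s-trans and would give an anti-Bredt alkene, and the mixture is kept at or below 23 °C so that any spirocyclopropane of the wrong geometry stays closed and is removed by chromatography instead of opening to an achiral zwitterion.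

Step 8
Reactants: 14 methyl (8S)-6-(tert-butyldimethylsilyloxy)-2-ethoxy-3,8-dimethyl-1,4,7,8-tetrahydroazulene-5-carboxylate
Product: 15 methyl (8S)-2-ethoxy-3,8-dimethyl-6-oxo-1,4,5,6,7,8-hexahydroazulene-5-carboxylate (C5 epimers in equilibrium with the enol)
Conditions: Bu4NF, THF, 0 °C; then AcOH (1 equiv)
Reagents that add atoms: none
Why: Fluoride-mediated cleavage of the silyl enol ether releases the stabilised β-keto ester enolate under basic conditions that leave the ethoxycyclopentadiene and C10 untouched.

Step 9
Reactants: 15 methyl (8S)-2-ethoxy-3,8-dimethyl-6-oxo-1,4,5,6,7,8-hexahydroazulene-5-carboxylate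
Product: 16 methyl (5S,6R,8S)-2-ethoxy-6-hydroxy-3,8-dimethyl-1,4,5,6,7,8-hexahydroazulene-5-carboxylate
Conditions: Zn(BH4)2, Et2O, −20 °C; aqueous NH4Cl
Reagents that add atoms: none
Why: In this chelation-controlled borohydride reduction of an α-substituted β-keto ester, zinc holds the two carbonyl groups in a planar chelate and hydride attacks C8 anti to the C6 branch of C7 to give the cis hydroxy ester, while C7 equilibrates through the enol so that, under Curtin–Hammett control, the chelate reduced fastest should be the one whose open face is also remote from the C10 methyl group, which places O8, the C7 ester and the C10 methyl all cis (7S, 8R).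

Step 10
Reactants: 16 methyl (5S,6R,8S)-2-ethoxy-6-hydroxy-3,8-dimethyl-1,4,5,6,7,8-hexahydroazulene-5-carboxylate
Product: 19 (5S,6R,8S)-6-hydroxy-5-(2-hydroxypropan-2-yl)-3,8-dimethyl-4,5,6,7,8,8a-hexahydroazulen-2(1H)-one as a mixture of C8a (guaiane C1) epimers, via methyl ketone 17 (not isolated), via ethoxydiene diol 18 (not isolated)
Conditions: MeMgBr (6 equiv), THF, 0 to 23 °C; then 1 M HCl, THF–H2O, 0 °C
Reagents that add atoms: methylmagnesium bromide, C[Mg]Br; water, O
Why: Double Grignard addition to the ester of a β-hydroxy ester builds the C11 carbinol while the C8 alkoxide (and the cyclopentadienide, should it be metalated) stays inert, and aqueous acid then hydrolyses the alkoxydiene by protonation on carbon and loss of ethanol to unveil the C3 enone without touching C7, C8 or C10.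

Step 11
Reactants: 19 (5S,6R,8S)-6-hydroxy-5-(2-hydroxypropan-2-yl)-3,8-dimethyl-4,5,6,7,8,8a-hexahydroazulen-2(1H)-one (C8a epimer mixture)
Product: 20 (5S,6R,8S,8aR)-6-hydroxy-5-(2-hydroxypropan-2-yl)-3,8-dimethyl-4,5,6,7,8,8a-hexahydroazulen-2(1H)-one
Conditions: NaOMe (0.2 equiv), MeOH, 23 °C
Reagents that add atoms: none
Why: Base-mediated equilibration through the extended dienolate of the cyclopentenone moves any β,γ-unsaturated isomer into conjugation and should settle C1 as the more stable ring-fusion epimer 1R, in which the C10 methyl group can lie anti to C5 instead of being flanked by C2 and C5.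

Step 12
Reactants: 20 (5S,6R,8S,8aR)-6-hydroxy-5-(2-hydroxypropan-2-yl)-3,8-dimethyl-4,5,6,7,8,8a-hexahydroazulen-2(1H)-one, 21 angelic acid
Product: 23 (5S,6R,8S,8aR)-5-(2-hydroxypropan-2-yl)-3,8-dimethyl-2-oxo-1,2,4,5,6,7,8,8a-octahydroazulen-6-yl (Z)-2-methylbut-2-enoate, via mixed anhydride 22 (not isolated)
Conditions: 21, 2,4,6-Cl3C6H2COCl, Et3N, toluene, 23 °C; then 20, 75 °C
Reagents that add atoms: none
Why: Yamaguchi-type esterification through the mixed anhydride with 2,4,6-trichlorobenzoic acid, run without a nucleophilic catalyst, acylates only the secondary C8 hydroxyl at the unhindered angeloyl carbonyl (the tertiary C11 hydroxyl is too hindered) and transfers the Z acid without isomerisation to the tiglate.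

Step 13
Reactants: 23 (5S,6R,8S,8aR)-5-(2-hydroxypropan-2-yl)-3,8-dimethyl-2-oxo-1,2,4,5,6,7,8,8a-octahydroazulen-6-yl (Z)-2-methylbut-2-enoate
Product: 24 torilin
Conditions: Ac2O, DMAP, Et3N, CH2Cl2, 40 °C
Reagents that add atoms: acetic anhydride, CC(=O)OC(C)=O
Why: Steglich acetylation with DMAP-activated acetic anhydride is the standard way to esterify a tertiary alcohol and should leave the enone, the angelate geometry and the four stereocentres untouched.

**Compound list**

1 | methyl acetoacetate | CC(=O)CC(=O)OC | starting material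
2 | methyl 2-diazo-3-oxobutanoate | CC(=O)C(=[N+]=[N-])C(=O)OC | intermediate
3 | methyl 3-(tert-butyldimethylsilyloxy)-2-diazobut-3-enoate | COC(=O)C(=[N+]=[N-])C(=C)O[Si](C)(C)C(C)(C)C | intermediate
4 | 2-methylcyclopentane-1,3-dione | CC1C(=O)CCC1=O | starting material
5 | 3-ethoxy-2-methylcyclopent-2-en-1-one | CCOC1=C(C)C(=O)CC1 | intermediate
6 | acetaldehyde | CC=O | starting material
7 | lithium 4-ethoxy-5-methylcyclopenta-1,4-dien-1-olate (lithium enolate of 5) | CCOC1=C(C)C(O[Li])=CC1 | intermediate (not isolated)
8 | 3-ethoxy-5-(1-hydroxyethyl)-2-methylcyclopent-2-en-1-one, diastereomer mixture | CCOC1=C(C)C(=O)C(C1)C(C)O | intermediate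
9 | 1-(4-ethoxy-3-methyl-2-oxocyclopent-3-en-1-yl)ethyl methanesulfonate | CCOC1=C(C)C(=O)C(C1)C(C)OS(C)(=O)=O | intermediate (not isolated)
10 | (E)-3-ethoxy-5-ethylidene-2-methylcyclopent-2-en-1-one | CCOC1=C(C)C(=O)/C(C1)=C/C | intermediate
11 | lithium (E)-3-ethoxy-5-ethylidene-2-methyl-1-[(trimethylsilyl)methyl]cyclopent-2-en-1-olate, racemic | CCOC1=C(C)C(O[Li])(C[Si](C)(C)C)/C(C1)=C/C | intermediate (not isolated)
12 | (E)-1-ethoxy-4-ethylidene-2-methyl-3-methylidenecyclopent-1-ene | CCOC1=C(C)C(=C)/C(C1)=C/C | intermediate
13 | methyl (1S,3R,7E)-1-[1-(tert-butyldimethylsilyloxy)ethenyl]-5-ethoxy-7-ethylidene-4-methylspiro[2.4]hept-4-ene-1-carboxylate | COC(=O)[C@@]1(C(=C)O[Si](C)(C)C(C)(C)C)C[C@@]12C(C)=C(OCC)C/C2=C\C | intermediate (not isolated)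
14 | methyl (8S)-6-(tert-butyldimethylsilyloxy)-2-ethoxy-3,8-dimethyl-1,4,7,8-tetrahydroazulene-5-carboxylate | COC(=O)C1=C(O[Si](C)(C)C(C)(C)C)C[C@H](C)C2=C(C1)C(C)=C(OCC)C2 | intermediate
15 | methyl (8S)-2-ethoxy-3,8-dimethyl-6-oxo-1,4,5,6,7,8-hexahydroazulene-5-carboxylate, C5 epimers and enol | COC(=O)C1C(=O)C[C@H](C)C2=C(C1)C(C)=C(OCC)C2 | intermediate
16 | methyl (5S,6R,8S)-2-ethoxy-6-hydroxy-3,8-dimethyl-1,4,5,6,7,8-hexahydroazulene-5-carboxylate | O[C@@H]1C[C@H](C)C2=C(C[C@@H]1C(=O)OC)C(C)=C(OCC)C2 | intermediate
17 | 1-[(5S,6R,8S)-2-ethoxy-6-hydroxy-3,8-dimethyl-1,4,5,6,7,8-hexahydroazulen-5-yl]ethan-1-one | O[C@@H]1C[C@H](C)C2=C(C[C@@H]1C(C)=O)C(C)=C(OCC)C2 | intermediate (not isolated)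
18 | (5S,6R,8S)-2-ethoxy-5-(2-hydroxypropan-2-yl)-3,8-dimethyl-1,4,5,6,7,8-hexahydroazulen-6-ol | O[C@@H]1C[C@H](C)C2=C(C[C@@H]1C(C)(C)O)C(C)=C(OCC)C2 | intermediate (not isolated)
19 | (5S,6R,8S)-6-hydroxy-5-(2-hydroxypropan-2-yl)-3,8-dimethyl-4,5,6,7,8,8a-hexahydroazulen-2(1H)-one, C8a epimer mixture | O[C@@H]1C[C@H](C)C2CC(=O)C(C)=C2C[C@@H]1C(C)(C)O | intermediate
20 | (5S,6R,8S,8aR)-6-hydroxy-5-(2-hydroxypropan-2-yl)-3,8-dimethyl-4,5,6,7,8,8a-hexahydroazulen-2(1H)-one | O[C@@H]1C[C@H](C)[C@H]2CC(=O)C(C)=C2C[C@@H]1C(C)(C)O | intermediate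
21 | angelic acid, (Z)-2-methylbut-2-enoic acid | C/C=C(/C)C(=O)O | starting material
22 | (Z)-2-methylbut-2-enoic 2,4,6-trichlorobenzoic anhydride | C/C=C(/C)C(=O)OC(=O)c1c(Cl)cc(Cl)cc1Cl | intermediate (not isolated)
23 | (5S,6R,8S,8aR)-5-(2-hydroxypropan-2-yl)-3,8-dimethyl-2-oxo-1,2,4,5,6,7,8,8a-octahydroazulen-6-yl (Z)-2-methylbut-2-enoate | C/C=C(/C)C(=O)O[C@@H]1C[C@H](C)[C@H]2CC(=O)C(C)=C2C[C@@H]1C(C)(C)O | intermediate
24 | torilin, (5S,6R,8S,8aR)-5-(2-acetoxypropan-2-yl)-3,8-dimethyl-2-oxo-1,2,4,5,6,7,8,8a-octahydroazulen-6-yl (Z)-2-methylbut-2-enoate | C/C=C(/C)C(=O)O[C@@H]1C[C@H](C)[C@H]2CC(=O)C(C)=C2C[C@@H]1C(C)(C)OC(C)=O | target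

**Step count and risks**

Total step count: 13. Longest linear sequence: 11 steps (steps 3 to 13, from 4); the diazo ester branch (steps 1 and 2) joins at step 7.

The three steps most likely to fail:

Step 7. The carbene may place its siloxyvinyl group on the enol ether flank of C5, which gives a spirocyclopropane that cannot enlarge. Heating to convert that isomer would pass through an open, achiral zwitterion and erode the enantiomeric purity. The sense of induction on this diene is also untested. The fallback sets out from 12 and 3 and comes back to the route at 18. The annulation is run without enantiocontrol, with dirhodium tetrapivalate Rh2(OPiv)4 in toluene and then at 80 °C, so that both spirocyclopropanes funnel to the racemic annulation product F1. This is carried as the racemate through the conditions of steps 8 and 9 to the racemic β-keto ester F2 and the racemic all-cis hydroxy ester F3. F3 is esterified with (S)-O-methylmandelic acid (DCC, DMAP, CH2Cl2), and the two diastereomeric esters are separated by chromatography: the (5S,6R,8S) mandelate F4 is kept and the (5R,6S,8R) mandelate F5 is discarded. Excess MeMgBr under the conditions of step 10 cleaves the mandelate of F4 and converts its methyl ester in the same operation, which gives the ethoxydiene diol 18, and the route continues from there unchanged.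

Step 9. Hydride may be delivered to the wrong face of C8 relative to the C10 methyl group, or the cis/trans selectivity at C7/C8 may be poor, because the bias of the seven-membered ring is only inferred. The fallback sets out from 15 and comes back at 16. Substrate control is replaced by catalyst control: a dynamic kinetic resolution of 15 with an NADPH-dependent ketoreductase (glucose and glucose dehydrogenase for cofactor recycling, phosphate buffer pH 7.5 to 8, DMSO co-solvent, 30 °C), chosen from a commercial enzyme panel for the cis-(8R) outcome. C7 racemises through the enol faster than the ketone is reduced, so the enzyme should fix C8 and with it C7 whatever the influence of C10. The product is 16 itself, so this fallback makes no new compound F0.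

Step 12. Acylation of the hindered C8 hydroxyl may be slow, and the activated angeloyl unit may isomerise from Z to E on prolonged heating, giving the tiglate. The fallback sets out from 20 and 6 and comes back at 23. O8 of 20 is acylated with 2-[bis(2,2,2-trifluoroethoxy)phosphoryl]propanoic acid (DCC, DMAP, CH2Cl2) to give the phosphonopropanoate F6. The Z alkene is then built in place by Still–Gennari olefination with acetaldehyde 6 (KN(SiMe3)2, 18-crown-6, THF, −78 °C), which should give 23 directly.

**Further compounds**

F1 | step 7 | racemic methyl 6-(tert-butyldimethylsilyloxy)-2-ethoxy-3,8-dimethyl-1,4,7,8-tetrahydroazulene-5-carboxylate | COC(=O)C1=C(O[Si](C)(C)C(C)(C)C)CC(C)C2=C(C1)C(C)=C(OCC)C2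
F2 | step 7 | racemic methyl 2-ethoxy-3,8-dimethyl-6-oxo-1,4,5,6,7,8-hexahydroazulene-5-carboxylate | COC(=O)C1C(=O)CC(C)C2=C(C1)C(C)=C(OCC)C2
F3 | step 7 | racemic methyl (5S*,6R*,8S*)-2-ethoxy-6-hydroxy-3,8-dimethyl-1,4,5,6,7,8-hexahydroazulene-5-carboxylate (both enantiomers written) | O[C@@H]1C[C@H](C)C2=C(C[C@@H]1C(=O)OC)C(C)=C(OCC)C2.O[C@H]1C[C@@H](C)C2=C(C[C@H]1C(=O)OC)C(C)=C(OCC)C2
F4 | step 7 | methyl (5S,6R,8S)-2-ethoxy-6-{[(2S)-2-methoxy-2-phenylacetyl]oxy}-3,8-dimethyl-1,4,5,6,7,8-hexahydroazulene-5-carboxylate | CO[C@@H](c1ccccc1)C(=O)O[C@@H]1C[C@H](C)C2=C(C[C@@H]1C(=O)OC)C(C)=C(OCC)C2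
F5 | step 7 | methyl (5R,6S,8R)-2-ethoxy-6-{[(2S)-2-methoxy-2-phenylacetyl]oxy}-3,8-dimethyl-1,4,5,6,7,8-hexahydroazulene-5-carboxylate | CO[C@@H](c1ccccc1)C(=O)O[C@H]1C[C@@H](C)C2=C(C[C@H]1C(=O)OC)C(C)=C(OCC)C2
F0 | step 9 | none | none
F6 | step 12 | (5S,6R,8S,8aR)-5-(2-hydroxypropan-2-yl)-3,8-dimethyl-2-oxo-1,2,4,5,6,7,8,8a-octahydroazulen-6-yl 2-[bis(2,2,2-trifluoroethoxy)phosphoryl]propanoate (epimers at the phosphonate carbon) | CC(C(=O)O[C@@H]1C[C@H](C)[C@H]2CC(=O)C(C)=C2C[C@@H]1C(C)(C)O)P(=O)(OCC(F)(F)F)OCC(F)(F)F
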